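## Retrosynthetic overview

1. Target 15 ⇒ bis-TIPS ether 14 by global fluoride desilylation.
2. 14 ⇒ furanone 6 + benzylic bromide 12: catalytic enantioselective C-benzylation of the aromatic furan-2-olate 13 derived from 6. This step destroys the furan aromaticity and creates the only stereocentre (quaternary, R).
3. 6 ⇒ 4-hydroxyphenylpyruvic acid 1 + glyoxylic acid 2: crossed aldol/lactonisation builds the butenolide, the only ring formed in the route (both benzene rings are bought); then double O-methylation and silylation.
4. 12 ⇒ 4-hydroxybenzaldehyde 7 + prenyl bromide 8: ortho C-prenylation, silylation, reduction, bromination.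

Assumption: the facial sense of the chiral ammonium catalyst on this new substrate class cannot be predicted with certainty; the catalyst [4,4-dibutyl-2,6-bis(3,4,5-trifluorophenyl)-4,5-dihydro-3H-dinaphtho[2,1-c:1',2'-e]azepinium bromide] is commercial as both antipodes, and is used as the one that delivers the (R)-product, judged from the first run.

## Route

Step 1
Reactants: 1 4-hydroxyphenylpyruvic acid; 2 glyoxylic acid monohydrate
Product: 4 rac-4-hydroxy-3-(4-hydroxyphenyl)-5-oxo-2,5-dihydrofuran-2-carboxylic acid, via open-chain aldol adduct 3 (not isolated)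
Conditions: aq. NaOH, 2 (2 equiv), Ar, 0 °C → rt; then 6 M HCl to pH 1, 40 °C
Reagents that add atoms: none
Why: Crossed aldol addition of the arylpyruvate enolate (its benzylic CH2 is the only enolisable site) to excess non-enolisable, highly electrophilic glyoxylate, then acid-induced γ-lactonisation and enolisation (the classical arylpyruvic acid + aldehyde route to 3-hydroxy-4-arylbutenolides); the new stereocentre is racemic and is erased in step 8.

Step 2
Reactants: 4 rac-4-hydroxy-3-(4-hydroxyphenyl)-5-oxo-2,5-dihydrofuran-2-carboxylic acid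
Product: 5 methyl rac-3-(4-hydroxyphenyl)-4-methoxy-5-oxo-2,5-dihydrofuran-2-carboxylate
Conditions: TMSCHN2 (2.1 equiv), PhMe/MeOH 3:1, 0 °C; AcOH quench
Reagents that add atoms: trimethylsilyldiazomethane, C[Si](C)(C)C=[N+]=[N-]
Why: Diazoalkane O-methylation is driven by protonation of the reagent, so the carboxylic acid and the acidic α-keto-lactone enol react well before the phenol, which is kept free by limiting the reagent to about two equivalents at 0 °C.

Step 3
Reactants: 5 methyl rac-3-(4-hydroxyphenyl)-4-methoxy-5-oxo-2,5-dihydrofuran-2-carboxylate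
Product: 6 methyl rac-4-methoxy-5-oxo-3-[4-(triisopropylsilyloxy)phenyl]-2,5-dihydrofuran-2-carboxylate
Conditions: TIPSCl, imidazole, DMF, rt
Reagents that add atoms: triisopropylsilyl chloride, CC(C)[Si](Cl)(C(C)C)C(C)C
Why: Standard imidazole-mediated silylation of the only remaining OH; the TIPS ether is chosen because it survives the carbonate base of step 8 yet falls to fluoride.

Step 4
Reactants: 7 4-hydroxybenzaldehyde; 8 prenyl bromide (1-bromo-3-methylbut-2-ene)
Product: 9 4-hydroxy-3-(3-methylbut-2-en-1-yl)benzaldehyde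
Conditions: aq. KOH, rt, 24 h
Reagents that add atoms: none
Why: Ortho C-alkylation of a phenoxide in water, where hydrogen bonding to the phenoxide oxygen diverts the allylic bromide to carbon; the para position is blocked, so only the ortho isomer forms, and the O-prenyl and bis-prenyl by-products are removed by chromatography (modest yield accepted at the first step of this branch).

Step 5
Reactants: 9 4-hydroxy-3-(3-methylbut-2-en-1-yl)benzaldehyde
Product: 10 3-(3-methylbut-2-en-1-yl)-4-(triisopropylsilyloxy)benzaldehyde
Conditions: TIPSCl, imidazole, DMF, rt → 40 °C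
Reagents that add atoms: triisopropylsilyl chloride, CC(C)[Si](Cl)(C(C)C)C(C)C
Why: Silyl protection of the phenol, needed so that the benzylic bromide made in step 7 cannot self-condense through a quinone methide and so that the phenol is not O-benzylated in step 8.

Step 6
Reactants: 10 3-(3-methylbut-2-en-1-yl)-4-(triisopropylsilyloxy)benzaldehyde
Product: 11 [3-(3-methylbut-2-en-1-yl)-4-(triisopropylsilyloxy)phenyl]methanol
Conditions: NaBH4, MeOH, 0 °C
Reagents that add atoms: none
Why: Chemoselective borohydride 1,2-reduction of the aldehyde; the trisubstituted alkene and the aryl TIPS ether are inert.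

Step 7
Reactants: 11 [3-(3-methylbut-2-en-1-yl)-4-(triisopropylsilyloxy)phenyl]methanol
Product: 12 4-(bromomethyl)-2-(3-methylbut-2-en-1-yl)-1-(triisopropylsilyloxy)benzene
Conditions: CBr4, PPh3, CH2Cl2, 0 °C; short silica plug, used at once
Reagents that add atoms: carbon tetrabromide, BrC(Br)(Br)Br
Why: Appel bromination converts the benzylic alcohol to the bromide under neutral conditions, so no HBr is available to add to the prenyl alkene or cleave the silyl ether.

Step 8
Reactants: 6 methyl rac-4-methoxy-5-oxo-3-[4-(triisopropylsilyloxy)phenyl]-2,5-dihydrofuran-2-carboxylate; 12 4-(bromomethyl)-2-(3-methylbut-2-en-1-yl)-1-(triisopropylsilyloxy)benzene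
Product: 14 methyl (2R)-4-methoxy-2-{[3-(3-methylbut-2-en-1-yl)-4-(triisopropylsilyloxy)phenyl]methyl}-5-oxo-3-[4-(triisopropylsilyloxy)phenyl]-2,5-dihydrofuran-2-carboxylate, via furan-2-olate ion pair 13 (not isolated)
Conditions: simplified Maruoka catalyst (5 mol%; the enantiomer that gives 2R), Cs2CO3 (2 equiv), 12 (1.2 equiv), degassed PhMe, Ar, −20 °C
Reagents that add atoms: none
Why: Proposed new method: carbonate removes the doubly activated ring C–H of 6 (α to the ester, vinylogous to the lactone carbonyl) to give the planar 6π-aromatic furan-2-olate 13, which enters toluene as a tight ion pair with the C2-symmetric binaphthyl ammonium cation that shields one face; the benzylic bromide then attacks the ester-bearing ring carbon (nucleophilic in both the ester-enolate and the vinylogous lactone-enolate resonance forms, and the site whose alkylation regenerates the conjugated α-methoxy-β-aryl butenolide), so aromaticity is broken and the quaternary (R) centre is set in one event; the closest known reaction type is chiral phase-transfer (Maruoka-type) asymmetric benzylation of cyclic β-keto esters, azlactones and 3-substituted benzofuran-2(3H)-ones, whose enolates are likewise aromatic heteroaryl-olates.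

Step 9
Reactants: 14 methyl (2R)-4-methoxy-2-{[3-(3-methylbut-2-en-1-yl)-4-(triisopropylsilyloxy)phenyl]methyl}-5-oxo-3-[4-(triisopropylsilyloxy)phenyl]-2,5-dihydrofuran-2-carboxylate
Product: 15 methyl (2R)-2-{[4-hydroxy-3-(3-methylbut-2-en-1-yl)phenyl]methyl}-3-(4-hydroxyphenyl)-4-methoxy-5-oxo-2,5-dihydrofuran-2-carboxylate
Conditions: TBAF (2.5 equiv), AcOH (2.5 equiv), THF, 0 °C → rt
Reagents that add atoms: none
Why: Fluoride-mediated cleavage of both aryl silyl ethers under acetic acid buffering, which spares the methyl ester, the lactone and the enol ether and avoids the acid-catalysed chroman cyclisation of the ortho-prenylphenol; the quaternary centre cannot epimerise.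

## Compound list

1 | 4-hydroxyphenylpyruvic acid [3-(4-hydroxyphenyl)-2-oxopropanoic acid] | O=C(O)C(=O)Cc1ccc(O)cc1 | starting material
2 | glyoxylic acid monohydrate (2,2-dihydroxyacetic acid) | O=C(O)C(O)O | starting material
3 | 2-hydroxy-3-(4-hydroxyphenyl)-4-oxopentanedioic acid (open-chain aldol adduct, diastereomer mixture, sodium salt in the flask) | O=C(O)C(O)C(c1ccc(O)cc1)C(=O)C(=O)O | intermediate
4 | rac-4-hydroxy-3-(4-hydroxyphenyl)-5-oxo-2,5-dihydrofuran-2-carboxylic acid | O=C(O)C1OC(=O)C(O)=C1c1ccc(O)cc1 | intermediate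
5 | methyl rac-3-(4-hydroxyphenyl)-4-methoxy-5-oxo-2,5-dihydrofuran-2-carboxylate | COC(=O)C1OC(=O)C(OC)=C1c1ccc(O)cc1 | intermediate
6 | methyl rac-4-methoxy-5-oxo-3-[4-(triisopropylsilyloxy)phenyl]-2,5-dihydrofuran-2-carboxylate | COC(=O)C1OC(=O)C(OC)=C1c1ccc(O[Si](C(C)C)(C(C)C)C(C)C)cc1 | intermediate
7 | 4-hydroxybenzaldehyde | O=Cc1ccc(O)cc1 | starting material
8 | prenyl bromide (1-bromo-3-methylbut-2-ene) | CC(C)=CCBr | starting material
9 | 4-hydroxy-3-(3-methylbut-2-en-1-yl)benzaldehyde | CC(C)=CCc1cc(C=O)ccc1O | intermediate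
10 | 3-(3-methylbut-2-en-1-yl)-4-(triisopropylsilyloxy)benzaldehyde | CC(C)=CCc1cc(C=O)ccc1O[Si](C(C)C)(C(C)C)C(C)C | intermediate
11 | [3-(3-methylbut-2-en-1-yl)-4-(triisopropylsilyloxy)phenyl]methanol | CC(C)=CCc1cc(CO)ccc1O[Si](C(C)C)(C(C)C)C(C)C | intermediate
12 | 4-(bromomethyl)-2-(3-methylbut-2-en-1-yl)-1-(triisopropylsilyloxy)benzene | CC(C)=CCc1cc(CBr)ccc1O[Si](C(C)C)(C(C)C)C(C)C | intermediate
13 | cesium 5-(methoxycarbonyl)-3-methoxy-4-[4-(triisopropylsilyloxy)phenyl]furan-2-olate (reacts as its ion pair with the chiral ammonium cation) | [Cs+].COC(=O)c1oc([O-])c(OC)c1-c1ccc(O[Si](C(C)C)(C(C)C)C(C)C)cc1 | intermediate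
14 | methyl (2R)-4-methoxy-2-{[3-(3-methylbut-2-en-1-yl)-4-(triisopropylsilyloxy)phenyl]methyl}-5-oxo-3-[4-(triisopropylsilyloxy)phenyl]-2,5-dihydrofuran-2-carboxylate | COC(=O)[C@]1(Cc2ccc(O[Si](C(C)C)(C(C)C)C(C)C)c(CC=C(C)C)c2)OC(=O)C(OC)=C1c1ccc(O[Si](C(C)C)(C(C)C)C(C)C)cc1 | intermediate
15 | methyl (2R)-2-{[4-hydroxy-3-(3-methylbut-2-en-1-yl)phenyl]methyl}-3-(4-hydroxyphenyl)-4-methoxy-5-oxo-2,5-dihydrofuran-2-carboxylate | COC(=O)[C@]1(Cc2ccc(O)c(CC=C(C)C)c2)OC(=O)C(OC)=C1c1ccc(O)cc1 | target

## Summary

Total step count: 9 (steps 1–3 make 6; steps 4–7 make 12; steps 8–9 join and finish).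
Longest linear sequence: 6 steps (7 → 9 → 10 → 11 → 12 → 14 → 15).

Steps most likely to fail:

Step 8 (low enantioselectivity, or sluggish alkylation of the fully substituted furanolate). The fallback sets out from 6 and 12 and gives up catalytic stereocontrol in favour of resolution. An achiral benzylation (K2CO3, cat. Bu4NBr, MeCN, rt) gives the racemic bis-silyl ether F1. Preparative chiral SFC on an amylose-type phase then separates the enantiomers, and the (R)-enantiomer is 14, where the route is rejoined before step 9. The configuration is confirmed by comparing the rotation and ECD of 15 with the natural product.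

Step 1 (self-aldol dimerisation and oxidative decay of 1 in aqueous alkali, and isolation of the very polar acid 4). The fallback sets out from 1 and moves the ring construction into the ester series in organic solvent. Esterification (MeOH, TMSCl, rt) gives methyl 4-hydroxyphenylpyruvate F2. A DBU-mediated crossed aldol with methyl glyoxylate in MeCN, with transesterifying lactonisation in the same pot, gives methyl 4-hydroxy-3-(4-hydroxyphenyl)-5-oxo-2,5-dihydrofuran-2-carboxylate F3. A single enol O-methylation (TMSCHN2, 1.1 equiv) then comes back to the route at 5.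

Step 4 (competing O-prenylation and bis-prenylation, low yield). The fallback sets out from 7 and replaces phenoxide C-alkylation by cross-coupling. Ortho-bromination (Br2, AcOH) gives 3-bromo-4-hydroxybenzaldehyde F4, and silylation (TIPSCl, imidazole, DMF) gives 3-bromo-4-(triisopropylsilyloxy)benzaldehyde F5. Stille coupling with tributyl(3-methylbut-2-en-1-yl)stannane (Pd(PPh3)4, DMF, 90 °C) then installs the linear prenyl group and comes back to the route at 10.

Further compounds

F1 | step 8 | racemic methyl 4-methoxy-2-{[3-(3-methylbut-2-en-1-yl)-4-(triisopropylsilyloxy)phenyl]methyl}-5-oxo-3-[4-(triisopropylsilyloxy)phenyl]-2,5-dihydrofuran-2-carboxylate | COC(=O)C1(Cc2ccc(O[Si](C(C)C)(C(C)C)C(C)C)c(CC=C(C)C)c2)OC(=O)C(OC)=C1c1ccc(O[Si](C(C)C)(C(C)C)C(C)C)cc1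
F2 | step 1 | methyl 3-(4-hydroxyphenyl)-2-oxopropanoate (methyl 4-hydroxyphenylpyruvate) | COC(=O)C(=O)Cc1ccc(O)cc1
F3 | step 1 | methyl rac-4-hydroxy-3-(4-hydroxyphenyl)-5-oxo-2,5-dihydrofuran-2-carboxylate | COC(=O)C1OC(=O)C(O)=C1c1ccc(O)cc1
F4 | step 4 | 3-bromo-4-hydroxybenzaldehyde | O=Cc1ccc(O)c(Br)c1
F5 | step 4 | 3-bromo-4-(triisopropylsilyloxy)benzaldehyde | O=Cc1ccc(O[Si](C(C)C)(C(C)C)C(C)C)c(Br)c1
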